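**Assumption:** the target has no stereocentre (the bridging CH carries two identical aryl groups and the SMILES shows no stereodescriptor), so it is achiral and is made as the single compound drawn, with no asymmetric step.

## Retrosynthetic overview

1. Building blocks: 2,4,6-trihydroxyacetophenone (1), prenyl bromide (2), the monomer 3-prenyl-2,4,6-trihydroxyacetophenone (3) and isovaleraldehyde (4).
2. Key disconnection: both aryl–CH bonds of the isopentylidene bridge. Forward, two molecules of 3 and one of 4 pass through carbinol 5 and ortho-quinone methide 6 to the target 7.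
3. Second disconnection: the aryl–prenyl bond, 3 ⇒ 1 + 2 (C-alkylation of the phloroglucinolate).
4. Rings: none is formed; both benzene rings come from 1. Prenylate first and bridge last, so that 3 has only one free ring carbon for the aldehyde.

## Route

**Step 1**
Reactants: 1 2,4,6-trihydroxyacetophenone; 2 prenyl bromide
Product: 3 1-[2,4,6-trihydroxy-3-(3-methylbut-2-en-1-yl)phenyl]ethan-1-one
Conditions: 1 (1.5 equiv), KOH (1.0 equiv), H2O, 0 °C; 2 (1.0 equiv) dropwise, 0 °C → rt, 2 h; 1 M HCl to pH 3–4, EtOAc, SiO2 chromatography (excess 1 recovered)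
Reagents that add atoms: none
Why: C-alkylation of the ambident phloroglucinolate with a soft allylic bromide is favoured in water, where the phenoxide oxygens are hydrogen-bonded; the two free ring carbons of 1 are equivalent, so one mono-C-prenyl product forms, and excess 1 limits diprenylation (expect about 35–45 %).

**Step 2**
Reactants: 3 1-[2,4,6-trihydroxy-3-(3-methylbut-2-en-1-yl)phenyl]ethan-1-one (2.1 equiv); 4 isovaleraldehyde (1.0 equiv)
Product: 7 1,1'-{(3-methylbutane-1,1-diyl)bis[2,4,6-trihydroxy-5-(3-methylbut-2-en-1-yl)-3,1-phenylene]}bis(ethan-1-one) (CNP0215781.0), via benzylic carbinol 5 (not isolated), via ortho-quinone methide 6 (not isolated)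
Conditions: KOH (10 mol %), degassed MeOH–H2O, Ar, 0 °C → rt, 12 h; 1 M HCl to pH 3, EtOAc, SiO2 chromatography
Reagents that add atoms: none
Why: Base-catalysed phenol–aldehyde hydroxyalkylation (Lederer–Manasse type) at the only free ring carbon of 3 gives carbinol 5, which dehydrates to ortho-quinone methide 6, and Michael (Friedel–Crafts-type) addition of a second molecule of 3 gives 7; the phenol/phenoxide buffer (about pH 8) spares the prenyl groups and suppresses aldehyde self-aldol, and the new bridging carbon bears two identical aryl groups, so no stereocentre arises.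

## Compound list

1 | 2,4,6-trihydroxyacetophenone (phloroacetophenone, sold as the monohydrate) | CC(=O)c1c(O)cc(O)cc1O | starting material
2 | prenyl bromide (1-bromo-3-methylbut-2-ene) | CC(C)=CCBr | starting material
3 | 1-[2,4,6-trihydroxy-3-(3-methylbut-2-en-1-yl)phenyl]ethan-1-one | CC(=O)c1c(O)cc(O)c(CC=C(C)C)c1O | intermediate
4 | isovaleraldehyde (3-methylbutanal) | CC(C)CC=O | starting material
5 | 1-[2,4,6-trihydroxy-3-(1-hydroxy-3-methylbutyl)-5-(3-methylbut-2-en-1-yl)phenyl]ethan-1-one (racemic carbinol, not isolated) | CC(=O)c1c(O)c(CC=C(C)C)c(O)c(C(O)CC(C)C)c1O | intermediate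
6 | 4-acetyl-3,5-dihydroxy-2-(3-methylbut-2-en-1-yl)-6-(3-methylbutylidene)cyclohexa-2,4-dien-1-one (ortho-quinone methide, alkene geometry undefined, not isolated) | CC(=O)C1=C(O)C(=CCC(C)C)C(=O)C(CC=C(C)C)=C1O | intermediate
7 | 1,1'-{(3-methylbutane-1,1-diyl)bis[2,4,6-trihydroxy-5-(3-methylbut-2-en-1-yl)-3,1-phenylene]}bis(ethan-1-one), achiral, C31H40O8 | CC(=O)c1c(O)c(CC=C(C)C)c(O)c(C(CC(C)C)c2c(O)c(CC=C(C)C)c(O)c(C(C)=O)c2O)c1O | target

## Summary

Total step count: 2. Longest linear sequence: 2 steps (1 → 3 → 7).

The route has only two steps, so both are ranked here, the riskier one first; there is no third step.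

**Step 2 (bridging).** The risks are that ortho-quinone methide 6 tautomerises to a styrene or is trapped by solvent before the second arylation, that 4 self-condenses, or that the electron-rich phenoxides are oxidised by air. The fallback sets out from 3 and comes back at 7. Compound 3 is combined with 4 and morpholine (1.1 equiv each) in EtOH at rt in a three-component Mannich (Betti) reaction. This gives the isolable, racemic aminoalkylphenol 1-[2,4,6-trihydroxy-3-[3-methyl-1-(morpholin-4-yl)butyl]-5-(3-methylbut-2-en-1-yl)phenyl]ethan-1-one F2. F2 is then heated with a second equivalent of 3 in toluene at 80 °C. Morpholine is expelled, 6 is released slowly in the presence of its nucleophile, and 7 results.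

**Step 1 (C-prenylation).** The risks are O-prenylation, 3,5-diprenylation and gem-diprenylation, which lower the yield and complicate purification. The fallback reverses the order of the two bond formations; it sets out from 1 and comes back at 7. An excess of 1 (4 equiv, the surplus recovered) is condensed with 4 (1 equiv) under KOH (10 mol %) in degassed MeOH–H2O. This gives 1,1'-[(3-methylbutane-1,1-diyl)bis(2,4,6-trihydroxy-3,1-phenylene)]bis(ethan-1-one) F1. Each ring of F1 has only one free ring carbon, which is exactly the position that must carry the prenyl group. Double C-alkylation with 2 (2.1 equiv) and KOH (2.0 equiv) in water at 0 °C therefore gives 7 directly.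

## Further compounds

F1 | step 1 | 1,1'-[(3-methylbutane-1,1-diyl)bis(2,4,6-trihydroxy-3,1-phenylene)]bis(ethan-1-one) | CC(=O)c1c(O)cc(O)c(C(CC(C)C)c2c(O)cc(O)c(C(C)=O)c2O)c1O
F2 | step 2 | 1-[2,4,6-trihydroxy-3-[3-methyl-1-(morpholin-4-yl)butyl]-5-(3-methylbut-2-en-1-yl)phenyl]ethan-1-one (racemic) | CC(=O)c1c(O)c(CC=C(C)C)c(O)c(C(CC(C)C)N2CCOCC2)c1O
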